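**Plan**
- Retrosynthesis: the C8–O ester bond and the silyl ether are cut first, the exocyclic C11=C13 alkene is traced to a Mannich base, and the furanone C3–O bond is opened to a C10 carbinol flanked by a C1/C3 1,3-diketone.
- Enabling feature: C3 and C8 both carry oxygen and lie 1,6 to each other along either arc of the ten-membered carbocycle (C3–C4–C5–C6–C7–C8 and C3–C2–C1–C10–C9–C8). Rejoining them gives an octalin (ring A = C3 to C8 through C4–C7, ring B = C8 to C3 through C9, C10, C1, C2) whose ring-fusion alkene C3=C8 is cleaved by ozone.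
- The octalin is a Birch-reduced tetralin; the tetralin is cut at C7–C8 (Friedel–Crafts), C7–C11 (Horner–Wadsworth–Emmons) and C4–C5 (auxiliary-controlled Michael addition to tert-butyl acrylate).
- Forward order of rings: ring A (step 5), ring B by dearomatisation (step 8), γ-lactone (step 9), ten-membered ring by cleavage of C3=C8 (step 14), furanone (step 15).
- Stereochemistry: C4 from the oxazolidinone auxiliary; C6 and C7 by hydroboration anti to the C4 substituent; C10 by hydroxyl-directed osmylation from the C15 face; C8 by hydride reduction of the bridged ketone; the Z ester geometry comes with angelic acid.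

Key step: step 14

Remark: target numbering (C1–C15) is used for all intermediates; C11 of 19–31 is formed as an epimer mixture, is erased in step 18 and is left undefined in the SMILES; changes of the C4 and C7 descriptors along the route come from CIP priorities only, not from inversion.

Step 1
Reactants: 1 4-methylphenylacetyl chloride; 2 (R)-4-benzyl-1,3-oxazolidin-2-one
Product: 3 (R)-4-benzyl-3-[2-(4-methylphenyl)acetyl]-1,3-oxazolidin-2-one
Conditions: 2, nBuLi, THF, −78 °C; then 1, −78 → 0 °C
Reagents that add atoms: none
Why: N-acylation of the lithiated oxazolidinone by an acid chloride is the standard way of attaching the auxiliary and creates no stereocentre.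

Step 2
Reactants: 3 N-acyl oxazolidinone; 4 tert-butyl acrylate
Product: 5 tert-butyl (4R)-5-[(4R)-4-benzyl-2-oxo-1,3-oxazolidin-3-yl]-4-(4-methylphenyl)-5-oxopentanoate
Conditions: TiCl4 (1.05 equiv), iPr2NEt (1.1 equiv), CH2Cl2, −78 → 0 °C; then 4, 0 °C
Reagents that add atoms: none
Why: Auxiliary-controlled asymmetric Michael addition, in which the chelated Z titanium enolate is shielded on one face by the benzyl group so that the acrylate is attacked from the open face, should set C4 in the sense required by the target (4R in 5 by CIP).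

Step 3
Reactants: 5 Michael adduct
Product: 6 tert-butyl (4R)-5-hydroxy-4-(4-methylphenyl)pentanoate
Conditions: LiBH4, MeOH (1 equiv), THF, 0 °C
Reagents that add atoms: none
Why: Reductive cleavage of the N-acyl oxazolidinone by LiBH4 is faster than reduction of the tert-butyl ester and should release C15 as the primary alcohol without touching the benzylic stereocentre, the auxiliary being recovered.

Step 4
Reactants: 6 hydroxy ester
Product: 7 tert-butyl (4R)-4-(4-methylphenyl)-5-(pivaloyloxy)pentanoate
Conditions: pivaloyl chloride, pyridine, DMAP (cat.), CH2Cl2, 0 °C → rt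
Reagents that add atoms: pivaloyl chloride, CC(C)(C)C(=O)Cl
Why: Acylation of the primary alcohol gives a pivalate, chosen because it survives strong acid, NaH and borane and later leaves under hydroxide together with the ethyl ester.

Step 5
Reactants: 7 pivalate tert-butyl ester
Product: 10 [(1R)-6-methyl-4-oxo-1,2,3,4-tetrahydronaphthalen-1-yl]methyl pivalate, via carboxylic acid 8 (not isolated), via mixed trifluoroacetic anhydride 9 (not isolated)
Conditions: CF3CO2H/CH2Cl2 1:4, rt; evaporate; (CF3CO)2O (2 equiv), CF3SO3H (0.1 equiv), CH2Cl2, 0 °C → rt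
Reagents that add atoms: none
Why: Acidolysis of the tert-butyl ester followed by intramolecular Friedel–Crafts acylation through the mixed anhydride should close ring A (C7–C8 bond) at either of the two equivalent positions ortho to the side chain, and the benzylic C4 centre cannot epimerise under acid.

Step 6
Reactants: 10 tetralone; 11 triethyl phosphonoacetate
Product: 13 ethyl 2-[(4R)-7-methyl-4-(pivaloyloxymethyl)-3,4-dihydronaphthalen-1-yl]acetate, via exocyclic ylidene ester 12 (not isolated)
Conditions: NaH, 11, THF, 65 °C; then NaOEt (0.2 equiv), EtOH, rt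
Reagents that add atoms: none
Why: Horner–Wadsworth–Emmons olefination of the aryl ketone followed by base-mediated deconjugation, which moves the double bond into the ring (C6=C7) and relieves the peri strain of the exocyclic ester, creates no stereocentre and leaves the non-acidic C4 centre alone.

Step 7
Reactants: 13 dihydronaphthalene ester
Product: 15 ethyl 2-[(1R,2R,4R)-2-hydroxy-7-methyl-4-(pivaloyloxymethyl)-1,2,3,4-tetrahydronaphthalen-1-yl]acetate, via alkylborane 14 (not isolated)
Conditions: BH3·SMe2 (1.2 equiv), THF, 0 °C → rt; then 30% H2O2, aq. NaOAc, 0 °C → rt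
Reagents that add atoms: hydrogen peroxide, OO
Why: Hydroboration–oxidation adds H–B syn, with boron on C6 (the less substituted, non-benzylic alkene carbon) and hydrogen on C7, from the face opposite the pseudoaxial C4 substituent, which should place the C6 hydroxyl trans and the C7 side chain cis to C15.

Step 8
Reactants: 15 hydroxy diester
Product: 17 2-[(1R,2R,4R)-2-hydroxy-4-(hydroxymethyl)-7-methyl-1,2,3,4,5,8-hexahydronaphthalen-1-yl]acetic acid, via lithium carboxylate 16 (not isolated)
Conditions: LiOH·H2O (5 equiv), THF/MeOH/H2O, 60 °C; evaporate to dryness; Li (12 equiv), NH3(l)/THF, t-BuOH, −78 → −33 °C; NH4Cl; then 1 M HCl to pH 3, 0 °C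
Reagents that add atoms: lithium hydroxide, [Li+].[OH-]
Why: Saponification followed by Birch reduction should work because the carboxylate and alkoxides are inert to the dissolved metal and the 1,2,4-trialkylbenzene is protonated at its two unsubstituted para carbons (C2 and C9), which leaves the C3=C8 and C1=C10 double bonds on the alkyl-bearing carbons and does not touch C4, C6 or C7.

Step 9
Reactants: 17 diene dihydroxy acid
Product: 18 diene hydroxy lactone (4R,6R,7R; trans-fused 12,6-lactone, free 15-OH)
Conditions: pyridinium p-toluenesulfonate (0.1 equiv), toluene, 4 Å molecular sieves, 60 °C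
Reagents that add atoms: none
Why: Acid-catalysed γ-lactonisation (5-exo-trig acyl substitution by the C6 hydroxyl) under conditions too mild to move the skipped diene should give the trans-fused lactone, which locks ring A with the C15 hydroxymethyl group pseudoaxial.

Step 10
Reactants: 18 diene hydroxy lactone
Product: 19 Mannich base of 18 (CH2NMe2 on C11)
Conditions: LiN(iPr)2 (2.3 equiv), THF, −78 °C; [Me2N=CH2]I (3 equiv), −78 → 0 °C
Reagents that add atoms: N,N-dimethylmethyleneiminium iodide (Eschenmoser's salt), C[N+](C)=C.[I-]
Why: Mannich reaction of the lactone enolate (the C15 alkoxide being a spectator) installs C13 as a β-dimethylamino group that masks the future α-methylene lactone against ozone, hydride and deconjugation, and the new C11 centre is of no consequence because step 18 removes it.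

Step 11
Reactants: 19 Mannich base
Product: 21 triol lactone (1R,4R,6R,7R,10S; cis-1,10-diol on the C15 face), via osmate ester 20 (not isolated)
Conditions: OsO4 (1.05 equiv), TMEDA (1.1 equiv), CH2Cl2, −78 °C; then sat. aq. Na2SO3, THF, 40 °C
Reagents that add atoms: osmium tetroxide, O=[Os](=O)(=O)=O
Why: Proposed new method: the oxo ligands of OsO4·TMEDA are hydrogen-bond acceptors, and the C15 hydroxyl, held pseudoaxial above the C2–C1 edge of ring B by the trans-lactone, should bind the reagent and guide the [3+2] addition to the upper face of the trisubstituted C1=C10 alkene (the tetrasubstituted C3=C8 alkene being too hindered to compete), so that both new C–O bonds come out cis to C15 (1R,10S); the closest known reaction type is the hydroxyl-directed dihydroxylation of cyclic allylic and homoallylic alcohols with OsO4·TMEDA, from which this case differs by a hydroxyl placed two atoms further from the alkene.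

Step 12
Reactants: 21 triol lactone
Product: 22 15-O-TBS 1,10-diol
Conditions: TBSCl (1.05 equiv), imidazole, CH2Cl2, 0 °C
Reagents that add atoms: tert-butyldimethylsilyl chloride, CC(C)(C)[Si](C)(C)Cl
Why: Silylation discriminates the primary C15 hydroxyl from the hindered secondary C1 and tertiary C10 hydroxyls.

Step 13
Reactants: 22 silyl ether diol
Product: 23 octalin α-ketol (4R,6R,7R,10S; C1 ketone, C10 tertiary hydroxyl, C3=C8 alkene)
Conditions: Dess–Martin periodinane (1.3 equiv), NaHCO3, CH2Cl2, 0 °C → rt
Reagents that add atoms: none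
Why: Dess–Martin oxidation converts the secondary C1 carbinol into the ketone, cannot touch the tertiary C10 hydroxyl, and is near-neutral, which should keep the β,γ-unsaturated ketone from moving into conjugation.

Step 14
Reactants: 23 octalin α-ketol
Product: 25 ten-membered 1,3,8-trione (4S,6R,7S,10S; free C10 hydroxyl), via methoxy hydroperoxide 24 (not isolated)
Conditions: CF3CO2H (1.2 equiv), CH2Cl2/MeOH 4:1, −78 °C; O3 (1.05 equiv, added as a titrated CH2Cl2 solution); Me2S (10 equiv), −78 → 0 °C; concentrate below 10 °C and use at once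
Reagents that add atoms: ozone, [O-][O+]=O
Why: Ozone adds to the electron-rich tetrasubstituted C3=C8 double bond in a 1,3-dipolar cycloaddition, the primary ozonide fragments by the Criegee mechanism into a ketone and a carbonyl oxide, methanol captures the latter as the α-methoxy hydroperoxide 24, and Me2S reduces this to the second ketone. The nearest precedent is the ozonolysis of Δ9,10-octalins, which delivers cyclodecane-1,6-diones. No ring is closed by bond formation: the ten-membered carbocycle emerges because the cleaved C3–C8 bond is the only bond shared by rings A and B, so the two six-membered rings merge into one. No stereocentre is created or touched, C4, C6, C7 and C10 being carried over from 23. The step needs chemoselectivity only, and the substrate secures it: C3=C8 is the sole alkene, the amine is shielded from ozone as its ammonium trifluoroacetate, and a single equivalent of ozone is dosed so that the enol of the new 1,3-diketone is spared. Base is excluded throughout, since the C8 carbonyl has the lactone oxygen in its β-position (E1cB loss of carboxylate) and medium-ring polyketones close transannular aldols readily.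

Step 15
Reactants: 25 ten-membered trione
Product: 26 furanone ketone (4S,6R,7S,10S; 3,10-epoxy-2-en-1-one with C8 ketone)
Conditions: pyridinium p-toluenesulfonate (0.2 equiv), 4 Å molecular sieves, CH2Cl2, rt; aq. NaHCO3 work-up
Reagents that add atoms: none
Why: Acid-catalysed cyclodehydration of the α'-hydroxy 1,3-diketone, in which the C10 hydroxyl adds to the C3 carbonyl (5-exo-trig) and water is lost, should give the 3(2H)-furanone, while the C8 ketone cannot be engaged (a four-membered ring would result) and C10 keeps its configuration because its C–O bond is not broken.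

Step 16
Reactants: 26 furanone ketone
Product: 27 (8R)-alcohol (4S,6R,7R,8R,10S; hydroxyl on the side of C11)
Conditions: NaBH4 (1.0 equiv), MeOH/CH2Cl2, −78 °C
Reagents that add atoms: none
Why: Borohydride reduction should pick the saturated C8 ketone over the vinylogous ester carbonyl C1 and the lactone, and hydride is expected to enter from the periphery of the bridged ring on the face flanked by H7 and not by the lactone methylene, which places the new hydroxyl cis to C11.

Step 17
Reactants: 27 (8R)-alcohol; 28 angelic acid
Product: 30 8-O-angelate (4S,6R,7S,8R,10S), via mixed anhydride 29 (not isolated)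
Conditions: 28, 2,4,6-trichlorobenzoyl chloride, Et3N, toluene, rt; then 27, toluene, 70 °C, no DMAP
Reagents that add atoms: none
Why: Yamaguchi-type esterification through the mixed anhydride acylates the hindered secondary C8 hydroxyl with retention, and leaving out a nucleophilic catalyst avoids the addition–elimination path by which angelates isomerise to tiglates.

Step 18
Reactants: 30 angelate Mannich base
Product: 32 α-methylene lactone silyl ether, via quaternary ammonium iodide 31 (not isolated)
Conditions: MeI (10 equiv), MeOH, rt; evaporate; sat. aq. NaHCO3/CH2Cl2, rt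
Reagents that add atoms: none
Why: N-methylation followed by Hofmann-type E1cB elimination of trimethylamine from the β-ammonio lactone under bicarbonate should unmask the α-methylene lactone without disturbing the angelate or the furanone, and it removes the C11 stereocentre.

Step 19
Reactants: 32 α-methylene lactone silyl ether
Product: 33 CNP0108636.1 (target)
Conditions: HF·pyridine, pyridine/THF, 0 °C → rt
Reagents that add atoms: none
Why: Fluoride-mediated cleavage of the primary silyl ether under buffered, non-basic conditions is compatible with the Michael-acceptor lactone, the furanone and the Z-configured ester.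

**Compound list**
1 | 4-methylphenylacetyl chloride | Cc1ccc(CC(=O)Cl)cc1 | starting material
2 | (R)-4-benzyl-1,3-oxazolidin-2-one | O=C1N[C@H](Cc2ccccc2)CO1 | starting material
3 | (R)-4-benzyl-3-[2-(4-methylphenyl)acetyl]-1,3-oxazolidin-2-one | Cc1ccc(CC(=O)N2[C@H](Cc3ccccc3)COC2=O)cc1 | intermediate
4 | tert-butyl acrylate | C=CC(=O)OC(C)(C)C | starting material
5 | tert-butyl (4R)-5-[(4R)-4-benzyl-2-oxo-1,3-oxazolidin-3-yl]-4-(4-methylphenyl)-5-oxopentanoate | CC(C)(C)OC(=O)CC[C@@H](C(=O)N1[C@H](Cc2ccccc2)COC1=O)c1ccc(C)cc1 | intermediate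
6 | tert-butyl (4R)-5-hydroxy-4-(4-methylphenyl)pentanoate | CC(C)(C)OC(=O)CC[C@@H](CO)c1ccc(C)cc1 | intermediate
7 | tert-butyl (4R)-4-(4-methylphenyl)-5-(pivaloyloxy)pentanoate | CC(C)(C)OC(=O)CC[C@@H](COC(=O)C(C)(C)C)c1ccc(C)cc1 | intermediate
8 | (4R)-4-(4-methylphenyl)-5-(pivaloyloxy)pentanoic acid | OC(=O)CC[C@@H](COC(=O)C(C)(C)C)c1ccc(C)cc1 | intermediate
9 | (4R)-4-(4-methylphenyl)-5-(pivaloyloxy)pentanoic trifluoroacetic anhydride | O=C(CC[C@@H](COC(=O)C(C)(C)C)c1ccc(C)cc1)OC(=O)C(F)(F)F | intermediate
10 | [(1R)-6-methyl-4-oxo-1,2,3,4-tetrahydronaphthalen-1-yl]methyl pivalate (tetralone; its carbonyl carbon is the future C7) | O=C1CC[C@@H](COC(=O)C(C)(C)C)c2ccc(C)cc12 | intermediate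
11 | triethyl phosphonoacetate | CCOC(=O)CP(=O)(OCC)OCC | starting material
12 | ethyl (2E)-2-[(4R)-7-methyl-4-(pivaloyloxymethyl)-3,4-dihydronaphthalen-1(2H)-ylidene]acetate | CCOC(=O)/C=C1\CC[C@@H](COC(=O)C(C)(C)C)c2ccc(C)cc12 | intermediate
13 | ethyl 2-[(4R)-7-methyl-4-(pivaloyloxymethyl)-3,4-dihydronaphthalen-1-yl]acetate | CCOC(=O)CC1=CC[C@@H](COC(=O)C(C)(C)C)c2ccc(C)cc12 | intermediate
14 | alkylborane from 13, written as the monoalkylborane: 15 with BH2 in place of the ring hydroxyl, same configuration | CCOC(=O)C[C@H]1[C@H](B)C[C@@H](COC(=O)C(C)(C)C)c2ccc(C)cc12 | intermediate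
15 | ethyl 2-[(1R,2R,4R)-2-hydroxy-7-methyl-4-(pivaloyloxymethyl)-1,2,3,4-tetrahydronaphthalen-1-yl]acetate | CCOC(=O)C[C@H]1[C@H](O)C[C@@H](COC(=O)C(C)(C)C)c2ccc(C)cc12 | intermediate
16 | lithium 2-[(1R,2R,4R)-2-hydroxy-4-(hydroxymethyl)-7-methyl-1,2,3,4-tetrahydronaphthalen-1-yl]acetate | [Li+].[O-]C(=O)C[C@H]1[C@H](O)C[C@@H](CO)c2ccc(C)cc12 | intermediate
17 | 2-[(1R,2R,4R)-2-hydroxy-4-(hydroxymethyl)-7-methyl-1,2,3,4,5,8-hexahydronaphthalen-1-yl]acetic acid | OC(=O)C[C@H]1[C@H](O)C[C@@H](CO)C2=C1CC(C)=CC2 | intermediate
18 | diene hydroxy lactone, (4R,6R,7R): (3aR,5R,9bR)-5-(hydroxymethyl)-8-methyl-3a,4,5,6,9,9b-hexahydronaphtho[2,1-b]furan-2(1H)-one; C3=C8 and C1=C10 double bonds, lactone O on C6 and C11 on C7 (trans), C15 cis to C11 | C1C(=O)O[C@@H]2C[C@@H](CO)C3=C(CC(C)=CC3)[C@@H]12 | intermediate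
19 | Mannich base: 18 carrying CH2NMe2 on C11 (C11 epimers) | CN(C)CC1C(=O)O[C@@H]2C[C@@H](CO)C3=C(CC(C)=CC3)[C@@H]12 | intermediate
20 | osmate ester of 19: cyclic C1,C10 glycolate of hexavalent osmium on the C15 face, TMEDA adduct | CN(C)CC1C(=O)O[C@@H]2C[C@@H](CO)C3=C(C[C@]4(C)O[Os](=O)(=O)O[C@@H]4C3)[C@@H]12.CN(C)CCN(C)C | intermediate
21 | triol lactone, (1R,4R,6R,7R,10S): 19 with C1=C10 converted into a cis-1,10-diol, both hydroxyls on the face of C15, C3=C8 retained | CN(C)CC1C(=O)O[C@@H]2C[C@@H](CO)C3=C(C[C@](C)(O)[C@H](O)C3)[C@@H]12 | intermediate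
22 | 15-O-tert-butyldimethylsilyl ether of 21 | CN(C)CC1C(=O)O[C@@H]2C[C@@H](CO[Si](C)(C)C(C)(C)C)C3=C(C[C@](C)(O)[C@H](O)C3)[C@@H]12 | intermediate
23 | octalin α-ketol, (4R,6R,7R,10S): rings A and B fused through the C3=C8 alkene, C1 ketone, C10 tertiary hydroxyl and methyl, trans-12,6-lactone with CH2NMe2 on C11, C15–OTBS | CN(C)CC1C(=O)O[C@@H]2C[C@@H](CO[Si](C)(C)C(C)(C)C)C3=C(C[C@](C)(O)C(=O)C3)[C@@H]12 | intermediate
24 | α-methoxy hydroperoxide from 23, drawn with the hydroperoxy ketal at C8 and the ketone at C3 (the C3 regioisomer would behave alike) | CN(C)CC1C(=O)O[C@@H]2C[C@@H](CO[Si](C)(C)C(C)(C)C)C(=O)CC(=O)[C@@](C)(O)CC(OC)(OO)[C@@H]12 | intermediate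
25 | ten-membered trione, (4S,6R,7S,10S): cyclodecane ring C1–C10 with ketones at C1, C3 and C8, C10 hydroxyl and methyl, trans-12,6-lactone with CH2NMe2 on C11, C15–OTBS; may sit partly as its C3/C10 hemiketal | CN(C)CC1C(=O)O[C@@H]2C[C@@H](CO[Si](C)(C)C(C)(C)C)C(=O)CC(=O)[C@@](C)(O)CC(=O)[C@@H]12 | intermediate
26 | furanone ketone, (4S,6R,7S,10S): 3,10-epoxy-2-en-1-one (3(2H)-furanone bridging C3 and C10), C8 ketone, lactone with CH2NMe2, C15–OTBS | CN(C)CC1C(=O)O[C@@H]2C[C@@H](CO[Si](C)(C)C(C)(C)C)C3=CC(=O)[C@](C)(CC(=O)[C@@H]12)O3 | intermediate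
27 | (8R)-alcohol, (4S,6R,7R,8R,10S): 26 with the C8 ketone reduced, hydroxyl cis to C11 | CN(C)CC1C(=O)O[C@@H]2C[C@@H](CO[Si](C)(C)C(C)(C)C)C3=CC(=O)[C@](C)(C[C@@H](O)[C@@H]12)O3 | intermediate
28 | angelic acid, (Z)-2-methylbut-2-enoic acid | C/C=C(/C)C(=O)O | starting material
29 | angelic 2,4,6-trichlorobenzoic anhydride | C/C=C(/C)C(=O)OC(=O)c1c(Cl)cc(Cl)cc1Cl | intermediate
30 | 8-O-angelate of 27, (4S,6R,7S,8R,10S) | CN(C)CC1C(=O)O[C@@H]2C[C@@H](CO[Si](C)(C)C(C)(C)C)C3=CC(=O)[C@](C)(C[C@@H](OC(=O)/C(C)=C\C)[C@@H]12)O3 | intermediate
31 | trimethylammonium iodide of 30 | C[N+](C)(C)CC1C(=O)O[C@@H]2C[C@@H](CO[Si](C)(C)C(C)(C)C)C3=CC(=O)[C@](C)(C[C@@H](OC(=O)/C(C)=C\C)[C@@H]12)O3.[I-] | intermediate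
32 | 15-O-TBS ether of the target (α-methylene lactone in place), (4S,6R,7S,8R,10S) | C=C1C(=O)O[C@@H]2C[C@@H](CO[Si](C)(C)C(C)(C)C)C3=CC(=O)[C@](C)(C[C@@H](OC(=O)/C(C)=C\C)[C@@H]12)O3 | intermediate
33 | CNP0108636.1: (4S,6R,7S,8R,10S)-8-angeloyloxy-15-hydroxy-1-oxo-3,10-epoxygermacra-2,11(13)-dien-12,6-olide | C=C1C(=O)O[C@@H]2C[C@@H](CO)C3=CC(=O)[C@](C)(C[C@@H](OC(=O)/C(C)=C\C)[C@@H]12)O3 | target

**Count and risks**
Total steps: 19. Longest linear sequence: 19 steps (1 → 33); the route is fully linear.

Steps most likely to fail:

1. Step 11 (proposed new method). The hydrogen bond may be too weak over this distance to override the steric preference for attack on the lower face, anti to the pseudoaxial C15 group, so that the wrong face is hydroxylated. The reagent might also be delivered to the C3=C8 alkene. The fallback uses known chemistry and steric instead of directed control. It sets out from 19, whose hydroxyl is silylated (TBSCl, imidazole) to the silyl ether F1. Hydroxymercuration of F1 as its trifluoroacetate salt (Hg(OCOCF3)2, THF/H2O, 0 °C; then NaCl) is chemoselective for the trisubstituted alkene. It is an anti addition in which the bulky mercury should take the lower face, away from the pseudoaxial silyloxymethyl group, while water enters at the tertiary C10 from the upper face. This gives the chloromercurial F2 with the required C10 configuration. Oxidative demercuration (NaBH4, O2, DMF) replaces mercury by hydroxyl and gives the 1,10-diol F3 as C1 epimers, which does not matter. Dess–Martin oxidation of F3 rejoins the route at 23.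

2. Step 14. Ozone may go on to attack the enol of the freshly formed 1,3-diketone. The peroxidic intermediate may fragment next to the α-ketol, or the lactone carboxylate may be lost from the β-acyloxy ketone during concentration. The fallback reverses the order of cleavage and C1 oxidation. It sets out from diol 22, which is ozonised as its trifluoroacetate salt (CH2Cl2/MeOH, −78 °C; Me2S) to the 1,10-dihydroxy-3,8-dione F4, expected largely as transannular hemiketals, so that no 1,3-dicarbonyl unit is exposed to ozone. Dess–Martin oxidation of the C1 carbinol of F4 then gives 25, where the route is rejoined.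

3. Step 16. Hydride may be delivered with poor or reversed facial selectivity at C8, or the furanone carbonyl may be reduced in competition. The fallback sets out from 26. If reduction favours the other face, the (8S)-alcohol F5 is taken on and esterified with angelic acid 28 under Mitsunobu conditions (PPh3, DIAD, toluene). This inverts C8 and delivers 30 directly, where the route is rejoined.

**Further compounds**
F1 | step 11 | 15-O-tert-butyldimethylsilyl ether of 19 (diene Mannich lactone) | CN(C)CC1C(=O)O[C@@H]2C[C@@H](CO[Si](C)(C)C(C)(C)C)C3=C(CC(C)=CC3)[C@@H]12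
F2 | step 11 | chloromercurial of F1: C10 hydroxyl on the C15 face, HgCl on C1 on the opposite face, C3=C8 retained | CN(C)CC1C(=O)O[C@@H]2C[C@@H](CO[Si](C)(C)C(C)(C)C)C3=C(C[C@](C)(O)[C@@H]([Hg]Cl)C3)[C@@H]12
F3 | step 11 | 1,10-diol with (10S) tertiary hydroxyl, C1 epimers, C15–OTBS | CN(C)CC1C(=O)O[C@@H]2C[C@@H](CO[Si](C)(C)C(C)(C)C)C3=C(C[C@](C)(O)C(O)C3)[C@@H]12
F4 | step 14 | (1R,4S,6R,7S,10S)-1,10-dihydroxy-3,8-dione of the ten-membered ring, C15–OTBS, lactone with CH2NMe2 | CN(C)CC1C(=O)O[C@@H]2C[C@@H](CO[Si](C)(C)C(C)(C)C)C(=O)C[C@@H](O)[C@@](C)(O)CC(=O)[C@@H]12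
F5 | step 16 | (8S)-alcohol, C8 epimer of 27 | CN(C)CC1C(=O)O[C@@H]2C[C@@H](CO[Si](C)(C)C(C)(C)C)C3=CC(=O)[C@](C)(C[C@H](O)[C@@H]12)O3
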